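**Strategy**

The target is an unsymmetrical diester: a cyclobutane with cis aryl groups whose two carboxyls carry C6-epimeric 2,4,7-trimethyloctahydrocyclopenta[c]pyridin-6-yl groups. Both alcohols come from one bicyclic ketone, and the route rests on closing its cyclopentane ring (C4a, C5, C6, C7, C7a) and its piperidine ring together. An intramolecular Pauson–Khand reaction of a nitrogen-tethered 1,7-enyne does this in one operation: the terminal vinyl unit C4a=C5 gains the ring-fusion bond C4a–C7a and the bond C5–C6, with C6 and its oxygen arriving as CO. The precursor is an acyclic N-Boc N-butynyl N-(2-methylbutenyl)amine. The core is made by directed double C–H arylation; Mitsunobu inversions form both esters.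

Key step: step 5

Remark on the structure: the SMILES defines a cyclobutane with the two aryl groups cis; the carboxyl trans to both aryls carries the (6S)-alkoxy group (oxygen cis to the 7-methyl) and the carboxyl cis to both aryls carries the (6R)-alkoxy group (oxygen trans to the 7-methyl). Locants follow cyclopenta[c]pyridine numbering (C1, N2, C3, C4, C4a, C5, C6, C7, C7a).

Assumption: Taniaphos is taken to induce the same sense in step 2 as with simple (E)-allylic bromides, so the (S,S)-ligand should give (R)-4; otherwise the antipodal ligand is used.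

Assumption: acid 16 is bought as the pure trans isomer.

**Route**

Step 1
Reactants: 1 (E)-1,4-dibromobut-2-ene (3 equiv); 2 tert-butyl N-tosylcarbamate
Product: 3 tert-butyl N-[(E)-4-bromobut-2-en-1-yl]-N-tosylcarbamate
Conditions: K2CO3, MeCN, 50 °C
Reagents that add atoms: none
Why: SN2 N-alkylation of the acidic sulfonyl carbamate, with the dibromide in excess so that only one bromide is displaced and the E alkene is kept.

Step 2
Reactants: 3 tert-butyl N-[(E)-4-bromobut-2-en-1-yl]-N-tosylcarbamate
Product: 4 tert-butyl N-[(2R)-2-methylbut-3-en-1-yl]-N-tosylcarbamate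
Conditions: MeMgBr, CuBr·SMe2 (2 mol %), (S,S)-Taniaphos (2.4 mol %), CH2Cl2, −75 °C
Reagents that add atoms: methylmagnesium bromide, C[Mg]Br
Why: Copper-catalysed asymmetric allylic alkylation (SN2′) delivers methyl to the γ-carbon on one alkene face under ligand control, which sets the future C4 stereocentre as R.

Step 3
Reactants: 4 tert-butyl N-[(2R)-2-methylbut-3-en-1-yl]-N-tosylcarbamate
Product: 5 tert-butyl N-[(2R)-2-methylbut-3-en-1-yl]carbamate
Conditions: Mg turnings, MeOH, sonication, rt
Reagents that add atoms: none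
Why: Reductive N–S cleavage of an N-acyl sulfonamide by electron transfer from magnesium should leave the Boc group, the alkene and the stereocentre untouched.

Step 4
Reactants: 5 tert-butyl N-[(2R)-2-methylbut-3-en-1-yl]carbamate; 6 1-bromobut-2-yne
Product: 7 tert-butyl N-(but-2-yn-1-yl)-N-[(2R)-2-methylbut-3-en-1-yl]carbamate
Conditions: NaH, DMF, 0 °C to rt
Reagents that add atoms: none
Why: SN2 N-alkylation of the sodium carbamate with a propargylic bromide assembles the 1,7-enyne.

Step 5
Reactants: 7 tert-butyl N-(but-2-yn-1-yl)-N-[(2R)-2-methylbut-3-en-1-yl]carbamate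
Product: 8 tert-butyl (4R,4aR)-4,7-dimethyl-6-oxo-1,3,4,4a,5,6-hexahydro-2H-cyclopenta[c]pyridine-2-carboxylate (enone, C7=C7a)
Conditions: Co2(CO)8 (20 mol %), tetramethylthiourea (cat.), CO (1 atm), toluene, 70 °C
Reagents that add atoms: carbon monoxide, [C-]#[O+]
Why: The alkyne of 7 binds Co2(CO)6, the tethered vinyl group inserts into a Co–C bond to make C4a–C7a, CO inserts into the resulting Co–C5 bond and reductive elimination makes C5–C6 and C6–C7, which frees enone 8 and returns cobalt carbonyl under CO. This is the intramolecular Pauson–Khand reaction, a formal [2+2+1] cycloaddition, whose closest precedent is the cyclisation of heteroatom-tethered 1,7-enynes to bicyclo[4.3.0]nonenones. The piperidine ring closes in the insertion step by exo attack of the alkyne carbon C7a on the inner alkene carbon C4a through the four-atom tether C1–N2–C3–C4, and the cyclopentenone closes by the [2+2+1] union of C7=C7a, C4a–C5 and CO. The only new stereocentre, C4a, is set by the resident C4 methyl, which should take the pseudo-equatorial place in the chair-like metallacycle so that H4a ends cis to that methyl and C5 trans to it. Regiochemistry is not in question because the tether forces CO between C5 and C7, so the step needs only this diastereofacial selectivity, and the planar carbamate nitrogen favours the folded conformer needed for six-membered closure.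

Step 6
Reactants: 8 tert-butyl (4R,4aR)-4,7-dimethyl-6-oxo-1,3,4,4a,5,6-hexahydro-2H-cyclopenta[c]pyridine-2-carboxylate
Product: 10 tert-butyl (4R,4aR,7R,7aS)-4,7-dimethyl-6-oxooctahydro-2H-cyclopenta[c]pyridine-2-carboxylate, via 7-epi ketone 9 (not isolated)
Conditions: H2 (3 atm), 10% Pd/C, EtOAc, rt; filter; NaOMe (0.2 equiv), MeOH, rt
Reagents that add atoms: none
Why: Heterogeneous hydrogenation should add H2 syn on the enone face that carries H4a (the piperidine ring shields the other face), which sets C7a with a cis ring fusion, and methoxide then epimerises C7 through the enolate to the more stable ketone with the methyl on the convex face, trans to C1.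

Step 7
Reactants: 10 tert-butyl (4R,4aR,7R,7aS)-4,7-dimethyl-6-oxooctahydro-2H-cyclopenta[c]pyridine-2-carboxylate
Product: 11 (4R,4aR,6R,7R,7aS)-2,4,7-trimethyloctahydro-1H-cyclopenta[c]pyridin-6-ol (hydroxyl trans to the 7-methyl)
Conditions: LiAlH4 (excess), THF, 0 °C to reflux; then H2O
Reagents that add atoms: none
Why: LiAlH4 reduces the ketone (small hydride should attack the convex face syn to H4a and H7a, as with 2-alkylcyclopentanones, placing the hydroxyl trans to the 7-methyl) and at reflux reduces the Boc carbamate to the N-methyl group.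

Step 8
Reactants: 11 (4R,4aR,6R,7R,7aS)-2,4,7-trimethyloctahydro-1H-cyclopenta[c]pyridin-6-ol (part of the material)
Product: 12 (4R,4aR,6S,7R,7aS)-2,4,7-trimethyloctahydro-1H-cyclopenta[c]pyridin-6-yl 4-nitrobenzoate
Conditions: 4-nitrobenzoic acid, PPh3, DIAD, THF, 0 °C to rt
Reagents that add atoms: 4-nitrobenzoic acid, O=C(O)c1ccc(cc1)[N+](=O)[O-]
Why: Mitsunobu reaction, in which the carboxylate displaces the alkoxyphosphonium by SN2 and inverts C6 (should step 7 favour the other epimer, the same two steps applied to it supply 11).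

Step 9
Reactants: 12 (4R,4aR,6S,7R,7aS)-2,4,7-trimethyloctahydro-1H-cyclopenta[c]pyridin-6-yl 4-nitrobenzoate
Product: 13 (4R,4aR,6S,7R,7aS)-2,4,7-trimethyloctahydro-1H-cyclopenta[c]pyridin-6-ol (hydroxyl cis to the 7-methyl)
Conditions: K2CO3 (cat.), MeOH, rt
Reagents that add atoms: none
Why: Base-catalysed transesterification of the activated aryl ester with methanol frees the alcohol with retention at C6.

Step 10
Reactants: 14 4-iodo-2-methoxyphenol
Product: 15 1-(benzyloxy)-4-iodo-2-methoxybenzene
Conditions: BnBr, K2CO3, DMF, rt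
Reagents that add atoms: benzyl bromide, BrCc1ccccc1
Why: Williamson ether synthesis on the phenoxide gives a phenol protecting group that survives all later steps and leaves by hydrogenolysis.

Step 11
Reactants: 16 trans-3-(methoxycarbonyl)cyclobutane-1-carboxylic acid; 17 quinolin-8-amine
Product: 18 methyl trans-3-(quinolin-8-ylcarbamoyl)cyclobutane-1-carboxylate
Conditions: EDC·HCl, DMAP (cat.), CH2Cl2, rt
Reagents that add atoms: none
Why: Carbodiimide amide coupling installs the bidentate 8-aminoquinoline directing group under near-neutral conditions that do not epimerise the ring carbons.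

Step 12
Reactants: 18 methyl trans-3-(quinolin-8-ylcarbamoyl)cyclobutane-1-carboxylate; 15 1-(benzyloxy)-4-iodo-2-methoxybenzene (4 equiv)
Product: 19 methyl 2,4-bis[4-(benzyloxy)-3-methoxyphenyl]-3-(quinolin-8-ylcarbamoyl)cyclobutane-1-carboxylate (both aryl groups and the carbamoyl group mutually cis, ester trans to all three)
Conditions: Pd(OAc)2 (15 mol %), AgOAc (3 equiv), toluene, 110 °C
Reagents that add atoms: none
Why: 8-Aminoquinoline-directed β-C(sp3)–H arylation (divalent/tetravalent palladium cycle) cleaves at each ring methylene the C–H bond cis to the amide through a five-membered palladacycle and arylates it with retention, so both aryl groups should end cis to the amide carbon and trans to the ester already fixed in 16.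

Step 13
Reactants: 19 methyl 2,4-bis[4-(benzyloxy)-3-methoxyphenyl]-3-(quinolin-8-ylcarbamoyl)cyclobutane-1-carboxylate
Product: 20 methyl 2,4-bis[4-(benzyloxy)-3-methoxyphenyl]-3-[(tert-butoxycarbonyl)(quinolin-8-yl)carbamoyl]cyclobutane-1-carboxylate (same relative configuration)
Conditions: Boc2O, DMAP, MeCN, 60 °C
Reagents that add atoms: di-tert-butyl dicarbonate, CC(C)(C)OC(=O)OC(=O)OC(C)(C)C
Why: DMAP-catalysed N-acylation turns the robust secondary amide into a twisted, imide-like acyl donor without touching the ring stereocentres.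

Step 14
Reactants: 20 methyl 2,4-bis[4-(benzyloxy)-3-methoxyphenyl]-3-[(tert-butoxycarbonyl)(quinolin-8-yl)carbamoyl]cyclobutane-1-carboxylate
Product: 22 2,4-bis[4-(benzyloxy)-3-methoxyphenyl]-3-(methoxycarbonyl)cyclobutane-1-carboxylic acid (acid cis to both aryl groups, methyl ester trans), via peroxy acid 21 (not isolated)
Conditions: LiOH·H2O, 30% aq H2O2, THF/H2O, 0 °C; then aq Na2SO3; then 1 M HCl to pH 3
Reagents that add atoms: hydrogen peroxide, OO
Why: Hydroperoxide, a weakly basic α-effect nucleophile, should attack the activated acyl carbon in preference to the methyl ester and the carbamate carbonyl (as in imide auxiliary cleavage), and sulfite reduces the peroxy acid, so the congested carbon keeps its configuration.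

Step 15
Reactants: 22 2,4-bis[4-(benzyloxy)-3-methoxyphenyl]-3-(methoxycarbonyl)cyclobutane-1-carboxylic acid; 13 (4R,4aR,6S,7R,7aS)-2,4,7-trimethyloctahydro-1H-cyclopenta[c]pyridin-6-ol
Product: 23 1-methyl 3-[(4R,4aR,6R,7R,7aS)-2,4,7-trimethyloctahydro-1H-cyclopenta[c]pyridin-6-yl] 2,4-bis[4-(benzyloxy)-3-methoxyphenyl]cyclobutane-1,3-dicarboxylate (amino ester cis to both aryl groups, methyl ester trans)
Conditions: PPh3, DIAD, toluene/THF, 0 °C to rt
Reagents that add atoms: none
Why: Mitsunobu esterification uses the hindered carboxylate as an oxygen nucleophile, so the epimerisable acyl carbon is never activated, and SN2 inversion at C6 turns the 6S alcohol into the 6R ester with oxygen trans to the 7-methyl.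

Step 16
Reactants: 23 1-methyl 3-[(4R,4aR,6R,7R,7aS)-2,4,7-trimethyloctahydro-1H-cyclopenta[c]pyridin-6-yl] 2,4-bis[4-(benzyloxy)-3-methoxyphenyl]cyclobutane-1,3-dicarboxylate
Product: 25 2,4-bis[4-(benzyloxy)-3-methoxyphenyl]-3-{[(4R,4aR,6R,7R,7aS)-2,4,7-trimethyloctahydro-1H-cyclopenta[c]pyridin-6-yl]oxycarbonyl}cyclobutane-1-carboxylic acid (acid trans to both aryl groups), via trimethylstannyl ester 24 (not isolated)
Conditions: Me3SnOH, 1,2-dichloroethane, 80 °C; then pH 7 phosphate buffer
Reagents that add atoms: trimethyltin hydroxide, C[Sn](C)(C)O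
Why: Trimethyltin hydroxide cleaves the unhindered methyl ester under neutral conditions through the stannyl ester, sparing the hindered secondary ester and its cis-flanked α-carbon.

Step 17
Reactants: 25 2,4-bis[4-(benzyloxy)-3-methoxyphenyl]-3-{[(4R,4aR,6R,7R,7aS)-2,4,7-trimethyloctahydro-1H-cyclopenta[c]pyridin-6-yl]oxycarbonyl}cyclobutane-1-carboxylic acid; 11 (4R,4aR,6R,7R,7aS)-2,4,7-trimethyloctahydro-1H-cyclopenta[c]pyridin-6-ol
Product: 26 bis(benzyl ether) of the target: 1-[(4R,4aR,6S,7R,7aS)-2,4,7-trimethyloctahydro-1H-cyclopenta[c]pyridin-6-yl] 3-[(4R,4aR,6R,7R,7aS)-2,4,7-trimethyloctahydro-1H-cyclopenta[c]pyridin-6-yl] 2,4-bis[4-(benzyloxy)-3-methoxyphenyl]cyclobutane-1,3-dicarboxylate (C1 ester trans, C3 ester cis to both aryl groups)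
Conditions: PPh3, DIAD, THF, 0 °C to rt
Reagents that add atoms: none
Why: Mitsunobu esterification with SN2 inversion at C6 turns the 6R alcohol into the 6S ester with oxygen cis to the 7-methyl, the carboxylate attacking from the convex face.

Step 18
Reactants: 26 bis(benzyl ether) of the target
Product: 27 CNP0283097.4 (target)
Conditions: H2 (1 atm), 10% Pd/C, EtOAc/MeOH, rt
Reagents that add atoms: none
Why: Hydrogenolysis of the two aryl benzyl ethers frees the phenols, while the esters, the tertiary amines and the cyclobutane should be inert.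

**Compound list**

1 | (E)-1,4-dibromobut-2-ene | BrC/C=C/CBr | starting material
2 | tert-butyl N-tosylcarbamate | Cc1ccc(cc1)S(=O)(=O)NC(=O)OC(C)(C)C | starting material
3 | tert-butyl N-[(E)-4-bromobut-2-en-1-yl]-N-tosylcarbamate | Cc1ccc(cc1)S(=O)(=O)N(C/C=C/CBr)C(=O)OC(C)(C)C | intermediate
4 | tert-butyl N-[(2R)-2-methylbut-3-en-1-yl]-N-tosylcarbamate | Cc1ccc(cc1)S(=O)(=O)N(C[C@@H](C=C)C)C(=O)OC(C)(C)C | intermediate
5 | tert-butyl N-[(2R)-2-methylbut-3-en-1-yl]carbamate | CC(C)(C)OC(=O)NC[C@@H](C=C)C | intermediate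
6 | 1-bromobut-2-yne | CC#CCBr | starting material
7 | tert-butyl N-(but-2-yn-1-yl)-N-[(2R)-2-methylbut-3-en-1-yl]carbamate | CC#CCN(C[C@@H](C=C)C)C(=O)OC(C)(C)C | intermediate
8 | tert-butyl (4R,4aR)-4,7-dimethyl-6-oxo-1,3,4,4a,5,6-hexahydro-2H-cyclopenta[c]pyridine-2-carboxylate | O=C1C[C@H]2C(CN(C(=O)OC(C)(C)C)C[C@@H]2C)=C1C | intermediate
9 | tert-butyl (4R,4aR,7S,7aS)-4,7-dimethyl-6-oxooctahydro-2H-cyclopenta[c]pyridine-2-carboxylate (7-epi ketone) | O=C1C[C@H]2[C@H](CN(C(=O)OC(C)(C)C)C[C@@H]2C)[C@@H]1C | intermediate (not isolated)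
10 | tert-butyl (4R,4aR,7R,7aS)-4,7-dimethyl-6-oxooctahydro-2H-cyclopenta[c]pyridine-2-carboxylate | O=C1C[C@H]2[C@H](CN(C(=O)OC(C)(C)C)C[C@@H]2C)[C@H]1C | intermediate
11 | (4R,4aR,6R,7R,7aS)-2,4,7-trimethyloctahydro-1H-cyclopenta[c]pyridin-6-ol | O[C@@H]1C[C@H]2[C@H](CN(C)C[C@@H]2C)[C@H]1C | intermediate
12 | (4R,4aR,6S,7R,7aS)-2,4,7-trimethyloctahydro-1H-cyclopenta[c]pyridin-6-yl 4-nitrobenzoate | O=C(O[C@H]1C[C@H]2[C@H](CN(C)C[C@@H]2C)[C@H]1C)c1ccc(cc1)[N+](=O)[O-] | intermediate
13 | (4R,4aR,6S,7R,7aS)-2,4,7-trimethyloctahydro-1H-cyclopenta[c]pyridin-6-ol | O[C@H]1C[C@H]2[C@H](CN(C)C[C@@H]2C)[C@H]1C | intermediate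
14 | 4-iodo-2-methoxyphenol | COc1cc(I)ccc1O | starting material
15 | 1-(benzyloxy)-4-iodo-2-methoxybenzene | COc1cc(I)ccc1OCc1ccccc1 | intermediate
16 | trans-3-(methoxycarbonyl)cyclobutane-1-carboxylic acid | COC(=O)[C@H]1C[C@H](C(=O)O)C1 | starting material
17 | quinolin-8-amine | Nc1cccc2cccnc12 | starting material
18 | methyl trans-3-(quinolin-8-ylcarbamoyl)cyclobutane-1-carboxylate | COC(=O)[C@H]1C[C@H](C(=O)Nc2cccc3cccnc23)C1 | intermediate
19 | methyl 2,4-bis[4-(benzyloxy)-3-methoxyphenyl]-3-(quinolin-8-ylcarbamoyl)cyclobutane-1-carboxylate (aryls and carbamoyl mutually cis, ester trans) | COc1cc([C@@H]2[C@@H](C(=O)OC)[C@H](c3ccc(OCc4ccccc4)c(OC)c3)[C@@H]2C(=O)Nc2cccc3cccnc23)ccc1OCc1ccccc1 | intermediate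
20 | methyl 2,4-bis[4-(benzyloxy)-3-methoxyphenyl]-3-[(tert-butoxycarbonyl)(quinolin-8-yl)carbamoyl]cyclobutane-1-carboxylate | COc1cc([C@@H]2[C@@H](C(=O)OC)[C@H](c3ccc(OCc4ccccc4)c(OC)c3)[C@@H]2C(=O)N(C(=O)OC(C)(C)C)c2cccc3cccnc23)ccc1OCc1ccccc1 | intermediate
21 | 2,4-bis[4-(benzyloxy)-3-methoxyphenyl]-3-(methoxycarbonyl)cyclobutane-1-carboperoxoic acid (peroxy acid) | COc1cc([C@@H]2[C@@H](C(=O)OC)[C@H](c3ccc(OCc4ccccc4)c(OC)c3)[C@@H]2C(=O)OO)ccc1OCc1ccccc1 | intermediate (not isolated)
22 | 2,4-bis[4-(benzyloxy)-3-methoxyphenyl]-3-(methoxycarbonyl)cyclobutane-1-carboxylic acid (acid cis to both aryls) | COc1cc([C@@H]2[C@@H](C(=O)OC)[C@H](c3ccc(OCc4ccccc4)c(OC)c3)[C@@H]2C(=O)O)ccc1OCc1ccccc1 | intermediate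
23 | 1-methyl 3-[(4R,4aR,6R,7R,7aS)-2,4,7-trimethyloctahydro-1H-cyclopenta[c]pyridin-6-yl] 2,4-bis[4-(benzyloxy)-3-methoxyphenyl]cyclobutane-1,3-dicarboxylate | COc1cc([C@@H]2[C@@H](C(=O)OC)[C@H](c3ccc(OCc4ccccc4)c(OC)c3)[C@@H]2C(=O)O[C@@H]2C[C@H]3[C@H](CN(C)C[C@@H]3C)[C@H]2C)ccc1OCc1ccccc1 | intermediate
24 | trimethylstannyl ester of acid 25 | COc1cc([C@@H]2[C@@H](C(=O)O[Sn](C)(C)C)[C@H](c3ccc(OCc4ccccc4)c(OC)c3)[C@@H]2C(=O)O[C@@H]2C[C@H]3[C@H](CN(C)C[C@@H]3C)[C@H]2C)ccc1OCc1ccccc1 | intermediate (not isolated)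
25 | 2,4-bis[4-(benzyloxy)-3-methoxyphenyl]-3-{[(4R,4aR,6R,7R,7aS)-2,4,7-trimethyloctahydro-1H-cyclopenta[c]pyridin-6-yl]oxycarbonyl}cyclobutane-1-carboxylic acid | COc1cc([C@@H]2[C@@H](C(=O)O)[C@H](c3ccc(OCc4ccccc4)c(OC)c3)[C@@H]2C(=O)O[C@@H]2C[C@H]3[C@H](CN(C)C[C@@H]3C)[C@H]2C)ccc1OCc1ccccc1 | intermediate
26 | bis(benzyl ether) of the target | COc1cc([C@@H]2[C@@H](C(=O)O[C@H]3C[C@H]4[C@H](CN(C)C[C@@H]4C)[C@H]3C)[C@H](c3ccc(OCc4ccccc4)c(OC)c3)[C@@H]2C(=O)O[C@@H]2C[C@H]3[C@H](CN(C)C[C@@H]3C)[C@H]2C)ccc1OCc1ccccc1 | intermediate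
27 | CNP0283097.4 | COc1cc([C@@H]2[C@@H](C(=O)O[C@H]3C[C@H]4[C@H](CN(C)C[C@@H]4C)[C@H]3C)[C@H](c3ccc(O)c(OC)c3)[C@@H]2C(=O)O[C@@H]2C[C@H]3[C@H](CN(C)C[C@@H]3C)[C@H]2C)ccc1O | target

**Summary**

Total step count: 18.
Longest linear sequence: 13 steps (steps 1 to 9, then 15 to 18).

Steps most likely to fail:

Step 5. Alkene insertion at cobalt may show poor facial selectivity (a mixture at C4a), or the 1,7-enyne may turn over slowly under catalytic conditions. The fallback sets out from 7 and closes both rings under thermodynamic control with stoichiometric zirconocene. Cp2ZrCl2 and n-BuLi (2 equiv) in THF, −78 °C to rt, should give by reversible oxidative coupling the zirconacyclopentene F1, with the C4 methyl equatorial. Carbonylation (CO, 1 atm, 0 °C) and aqueous HCl work-up would then return the route at enone 8.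

Step 14. Hydroperoxide may attack the carbamate carbonyl instead of the crowded acyl carbon and merely return amide 19, or the carbon flanked by two cis aryl groups may epimerise in the basic medium. The fallback avoids the auxiliary altogether and sets out from acid 16. Carboxylate-directed β-C–H arylation (Pd(OAc)2, N-acetylglycine as ligand, Ag2CO3, hexafluoroisopropanol, 90 °C) with 15 should give first the racemic mono-arylated acid F2 (aryl cis to the acid) and, with further 15, the bis-arylated acid, returning at 22.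

Step 15. Displacement at the alkoxyphosphonium from the concave face may be outrun by elimination to the cyclopentene or by acylation of the reduced azodicarboxylate. The fallback sets out from 22 and forms the ester with retention from the other epimer. Cyanuric fluoride and pyridine in CH2Cl2 should give the acyl fluoride F3, a neutral acyl donor that resists ketene formation. Alcohol 11 and DMAP (CH2Cl2, 40 °C) would then acylate with retention at C6 and return at 23.

Further compounds

F1 | step 5 | bis(cyclopentadienyl)zirconacyclopentene from 7 (tert-butyl (4R,4aR)-4,7-dimethyl-6,6-bis(cyclopentadienyl)-6-zircona-1,3,4,4a,5,6-hexahydro-2H-cyclopenta[c]pyridine-2-carboxylate) | [Zr]1(C2C=CC=C2)(C2C=CC=C2)C[C@H]2C(CN(C(=O)OC(C)(C)C)C[C@@H]2C)=C1C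
F2 | step 14 | 2-[4-(benzyloxy)-3-methoxyphenyl]-3-(methoxycarbonyl)cyclobutane-1-carboxylic acid (racemic; aryl cis to the acid, methyl ester trans) | COc1cc([C@@H]2[C@@H](C(=O)OC)C[C@@H]2C(=O)O)ccc1OCc1ccccc1
F3 | step 15 | methyl 2,4-bis[4-(benzyloxy)-3-methoxyphenyl]-3-(fluorocarbonyl)cyclobutane-1-carboxylate (acyl fluoride cis to both aryls) | COc1cc([C@@H]2[C@@H](C(=O)OC)[C@H](c3ccc(OCc4ccccc4)c(OC)c3)[C@@H]2C(=O)F)ccc1OCc1ccccc1
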